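The readings come from a simulation for substances that don't exist.

Slowness sets the question here: after 60.0 min of dosing, Saturday's run still holds 85.0% of its electrophile and Friday's 70.8%.

| setting | Saturday's | Friday's | dusk | spring |
|---|---|---|---|---|
| electrophile | 0.80 M | 0.80 M | 0.80 M | 0.80 M |
| nucleophile | 1.5 M (fed, over 2.0 h) | 2.8 M (fed, over 2.0 h) | 1.20 M (fed, over 2.0 h) | 1.80 M (fed, over 2.0 h) |
| gas | 67 mM (held) | 67 mM (held) | 67 mM (held) | 67 mM (held) |
| remark | run made earlier; the fed solution adds 0.10 times the starting volume | run made earlier; the fed solution adds 0.10 times the starting volume | the fed solution adds 0.10 times the starting volume | the fed solution adds 0.10 times the starting volume |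
| time |  |  | 2.0 h | 2.0 h |

| run | time / min | electrophile / % | target / % |
|---|---|---|---|
| Saturday's | 3.00 | 101.1 | 0.1 |
| Saturday's | 10.0 | 99.6 | 0.2 |
| Saturday's | 15.0 | 98.4 | 1.0 |
| Saturday's | 25.0 | 96.7 | 2.1 |
| Saturday's | 40.0 | 94.8 | 7.4 |
| Saturday's | 50.0 | 88.4 | 9.8 |
| Saturday's | 60.0 | 85.0 | 11.3 |
| Friday's | 8.00 | 99.4 | 0.8 |
| Friday's | 15.0 | 97.4 | 1.1 |
| Friday's | 25.0 | 93.5 | 5.5 |
| Friday's | 30.0 | 92.3 | 5.2 |
| Friday's | 40.0 | 85.6 | 11.8 |
| Friday's | 50.0 | 79.9 | 15.6 |
| Friday's | 60.0 | 70.8 | 21.2 |

(standard deviation of a reading: 1 percentage point)

- charges are per starting volume, the dose included; the dosed solution carries all of it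
- at the start none of the gas is in solution
- a reading or a percentage of target counts all its forms, free or not
- what has gone from electrophile into another species counts as reacted, even if it can come back
- a reading of electrophile is of its free form alone

- part of the electrophile that has reacted at the end, dusk
- part of the electrophile that has reacted at the end, spring
- what raising the concentration of nucleophile from its lowest to its highest value here does to the part of the electrophile that has reacted (changes below 5 percentage points count as none) (it falls / it rises / no change)

Dusk and spring both charge more nucleophile than electrophile , and the earlier runs lose electrophile slowly, so I reckon a speed, not a ceiling. With f the fraction of electrophile left, a steady dose should make ln(1/f) grow with the charge and the square of the time. Friday's value is 2.12 times Saturday's, against a charge ratio of 1.87.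

Which numbers matter? A relative error in that exponent moves the fraction reacted, counted on the charge, by at most 0.368 times that error. The gas stands at 67 mM in every flask, so it drops out of the scaling. Dilution trims the exponent more at the end of the dose than at 60.0 min, but the readings already carry the earlier part; the net trim beyond them is about 3.33%, worth at most about 1.23% of the charge, so I drop it. Nucleophile used up counts: the mean charge falls short by 0.667 of what has reacted in molar terms, which at Friday's loss is 13.0% of dusk's charge, so I keep it.

The number itself I read off the two runs. Scaling both runs to the end of the dose gives the end exponent per molar of charge 0.472 M⁻¹. A first pass gives 43.3% reacted for dusk and 57.3% for spring. Net of nucleophile used, the exponents are 0.458 and 0.706, so I commit to 36.7% and 50.6%, a rise of 14 percentage points.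

The forecast, “after allowing for nucleophile consumption and dilution”, says 32% (25% to 39%) and 44% (35% to 53%), with the trend it rises, lower than mine .

The flask gives 35.2% for dusk and 47.3% for spring; it rises, by 12 points.

    electrophile + nucleophile → acid set free + target (k = 0.00740 M⁻¹ min⁻¹)
    nucleophile + acid set free ⇌ protonated nucleophile, settled at all times (K = 53.0 M⁻¹)
    acid set free + free base ⇌ salt of the base (K = 21.0 M⁻¹, k = 0.220 M⁻¹ min⁻¹)
    electrophile + acid set free → side product (k = 3.10 × 10⁻⁴ M⁻¹ min⁻¹)
    electrophile + target ⇌ idle adduct, settled at all times (K = 0.640 M⁻¹)
    gas ⇌ free base, rate k6*(csat - [free base]) (kL = 0.0220 min⁻¹)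

Dusk's exponent is 0.434 against my 0.458. The neighbouring flask is dusk with 3.0 M of nucleophile. The same end exponent gives a first pass of 75.8%, a net exponent of 1.23, and 70.8% reacted. That flask gives 64.4%, an exponent of 1.03. It ends with free nucleophile at 70% of its charge and 0.404 M of protonated nucleophile.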